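**Retrosynthetic overview**

1. Tropolone ring first, as in the biosynthesis: 3-methylorcinaldehyde 1 → [o-quinol 2] → stipitaldehyde 3 by oxidative dearomatisation and radical ring expansion; CHO → CH2OH then gives the o-quinone methide precursor 4.
2. C9 polyene: sorbaldehyde 5 + allyl phosphonium salt 6 → [ylide 7, 3Z isomer 8] → all-E nona-1,3,5,7-tetraene 9.
3. Key disconnection, a double retro-oxa-Diels–Alder: 9 + two molecules of tropolone o-quinone methide 10 (from 4) → [mono-adduct 11] → target 12. Both dihydropyran rings and all three stereocentres come from one catalyst-controlled pot.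
4. Ring order: tropolone → dihydropyran at the vinyl end → dihydropyran at the propenyl end. No protecting groups.

Assumptions: TropB and TropC are recombinant catalysts from routine E. coli expression; the (R)-catalyst in step 4 is assumed to give the R O–CH centres (to be confirmed on the first run, otherwise the (S)-catalyst is used); o-quinol 2 is drawn as its (R)-enantiomer, which is of no consequence because that centre is erased.

**Route**

Step 1
Reactants: 1 3-methylorcinaldehyde (2,4-dihydroxy-3,6-dimethylbenzaldehyde)
Product: 3 stipitaldehyde (2,4-dihydroxy-7-methyl-5-oxocyclohepta-1,3,6-triene-1-carbaldehyde), via o-quinol 2 (not isolated)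
Conditions: TropB + TropC (E. coli lysates), NADP+ (cat.), D-glucose/GDH, α-ketoglutarate (2 equiv), FeSO4 (cat.), Na ascorbate (cat.), air, KPi pH 7.5, 5% DMSO, 30 °C, one pot; acidify, EDTA, EtOAc
Reagents that add atoms: dioxygen, O=O
Why: This is the native enzyme pair on its native substrate: the flavin monooxygenase TropB hydroxylates C3 (enzymatic oxidative dearomatisation, setting the transient stereocentre of 2), then the Fe(II)/α-ketoglutarate dioxygenase TropC abstracts a hydrogen atom from the 3-methyl group and the primary radical undergoes a Dowd–Beckwith-type 1,2-shift ring expansion and oxidative aromatisation to the tropolone, which erases that stereocentre.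

Step 2
Reactants: 3 stipitaldehyde
Product: 4 2,4-dihydroxy-5-(hydroxymethyl)-6-methylcyclohepta-2,4,6-trien-1-one
Conditions: NaBH4 (2 equiv), MeOH–THF, 0 °C, 20 min; 1 M HCl to pH 5 at 0 °C, cold EtOAc extraction, used cold and acid-free
Reagents that add atoms: none
Why: Borohydride reduction of the aryl aldehyde is chemoselective because the tropolonate ring carbonyl is a vinylogous carboxylate and is not reduced at 0 °C; no stereocentre is formed.

Step 3
Reactants: 5 sorbaldehyde ((2E,4E)-hexa-2,4-dienal); 6 allyltriphenylphosphonium bromide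
Product: 9 (3E,5E,7E)-nona-1,3,5,7-tetraene, via allylidene ylide 7 (not isolated), via 3Z-tetraene 8 (not isolated)
Conditions: 6, KOtBu, THF, 0 °C; then 5, 0 °C → rt; pentane, filter; I2 (2 mol%), rt, daylight; Na2S2O3 wash, silica plug, cold concentration, BHT
Reagents that add atoms: none
Why: Wittig olefination with the semi-stabilised allyl ylide forms the new C3=C4 bond as an E/Z mixture without touching the two E bonds of sorbaldehyde, and iodine-catalysed E/Z equilibration converts the 3Z isomer 8 into the thermodynamically preferred all-E tetraene.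

Step 4
Reactants: 4 2,4-dihydroxy-5-(hydroxymethyl)-6-methylcyclohepta-2,4,6-trien-1-one (2.4 equiv); 9 (3E,5E,7E)-nona-1,3,5,7-tetraene (1 equiv)
Product: 12 (2R,3R)-8-hydroxy-2-{(1E,3E)-4-[(2R)-8-hydroxy-5-methyl-7-oxo-2,3,4,7-tetrahydrocyclohepta[b]pyran-2-yl]buta-1,3-dien-1-yl}-3,5-dimethyl-3,4-dihydrocyclohepta[b]pyran-7(2H)-one, via tropolone o-quinone methide 10 (not isolated), via mono-adduct 11 (not isolated)
Conditions: (R)-3,3′-bis(2,4,6-triisopropylphenyl)-BINOL N-triflylphosphoramide (5 mol%), 5 Å MS, CHCl3, −20 °C → rt, 4 added in portions, dark, Ar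
Reagents that add atoms: none
Why: Proposed new method: the chiral N-triflylphosphoramide dehydrates the vinylogous-acid benzylic alcohol 4 to the hydrogen-bonded (ion-paired) tropolone o-quinone methide 10, which adds twice to 9 in inverse-electron-demand oxa-Diels–Alder fashion, first at the unhindered vinyl end (11) and then at the methyl-capped propenyl end, each time with CH2 bonding to the outer carbon and O to the carbon whose developing positive charge is stabilised by the remaining polyene, so that suprafacial addition to the E-propenyl bond gives the 2,3-trans ring and the catalyst, bound only to the electrophile, presents the same face to both =CH(polyenyl) carbons and sets all three centres R; the closest known reaction types are the chiral phosphoric acid/N-triflylphosphoramide-catalysed enantioselective [4+2] cycloaddition of in situ generated o-quinone methides with unactivated styrenes and alkenes, and the thermal cycloaddition of tropolone o-quinone methides with alkenes.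

**Compound list**

1 | 3-methylorcinaldehyde (2,4-dihydroxy-3,6-dimethylbenzaldehyde) | Cc1cc(O)c(C)c(O)c1C=O | starting material
2 | o-quinol, (3R)-2,3-dihydroxy-3,6-dimethyl-4-oxocyclohexa-1,5-diene-1-carbaldehyde | O=CC1=C(O)[C@@](C)(O)C(=O)C=C1C | intermediate
3 | stipitaldehyde (2,4-dihydroxy-7-methyl-5-oxocyclohepta-1,3,6-triene-1-carbaldehyde) | Cc1cc(=O)c(O)cc(O)c1C=O | intermediate
4 | 2,4-dihydroxy-5-(hydroxymethyl)-6-methylcyclohepta-2,4,6-trien-1-one | Cc1cc(=O)c(O)cc(O)c1CO | intermediate
5 | sorbaldehyde, (2E,4E)-hexa-2,4-dienal | C/C=C/C=C/C=O | starting material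
6 | allyltriphenylphosphonium bromide | C=CC[P+](c1ccccc1)(c1ccccc1)c1ccccc1.[Br-] | starting material
7 | allylidenetriphenylphosphorane (ylide) | C=CC=P(c1ccccc1)(c1ccccc1)c1ccccc1 | intermediate
8 | (3Z,5E,7E)-nona-1,3,5,7-tetraene | C=C/C=C\C=C\C=C\C | intermediate
9 | (3E,5E,7E)-nona-1,3,5,7-tetraene | C=C/C=C/C=C/C=C/C | intermediate
10 | tropolone o-quinone methide, 2-hydroxy-6-methyl-5-methylidenecyclohepta-2,6-diene-1,4-dione | C=C1C(C)=CC(=O)C(O)=CC1=O | intermediate
11 | mono-adduct, (2R)-2-[(1E,3E,5E)-hepta-1,3,5-trien-1-yl]-8-hydroxy-5-methyl-3,4-dihydrocyclohepta[b]pyran-7(2H)-one | C/C=C/C=C/C=C/[C@H]1CCc2c(C)cc(=O)c(O)cc2O1 | intermediate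
12 | (2R,3R)-8-hydroxy-2-{(1E,3E)-4-[(2R)-8-hydroxy-5-methyl-7-oxo-2,3,4,7-tetrahydrocyclohepta[b]pyran-2-yl]buta-1,3-dien-1-yl}-3,5-dimethyl-3,4-dihydrocyclohepta[b]pyran-7(2H)-one | Cc1cc(=O)c(O)cc2c1C[C@@H](C)[C@H](/C=C/C=C/[C@H]1CCc3c(C)cc(=O)c(O)cc3O1)O2 | target

**Step count and risks**

Total step count: 4. Longest linear sequence: 3 steps (1 → 3 → 4 → 12); the tetraene branch is one step.

The three steps most likely to fail are step 4, step 1 and step 3, in that order.

Step 4 is the greatest risk. The second cycloaddition may choose the C3=C4 bond of mono-adduct 11 instead of the propenyl end. The endo methyl at the propenyl end may invert or erode the catalyst's facial preference relative to the vinyl end. The o-quinone methide may oligomerise, and the acid may polymerise the tetraene.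

The fallback sets out from compound 4 and comes back to the route at compound 12. It replaces the double cycloaddition on the preformed tetraene by two separate mono-cycloadditions on cheap symmetrical polyenes, used in excess so that site selectivity is no issue, followed by a diene-forming cross-metathesis. Each half is made with whichever catalyst antipode gives its R centre and is upgraded by chiral SFC if needed. With (E)-hexa-1,3,5-triene, 4 gives (2R)-2-[(1E)-buta-1,3-dien-1-yl]-8-hydroxy-5-methyl-3,4-dihydrocyclohepta[b]pyran-7(2H)-one F1. With (2E,4E)-hexa-2,4-diene, 4 gives (2R,3R)-8-hydroxy-3,5-dimethyl-2-[(1E)-prop-1-en-1-yl]-3,4-dihydrocyclohepta[b]pyran-7(2H)-one F2. Cross-metathesis of F1 with F2 (Hoveyda–Grubbs II, CH2Cl2, 40 °C, propene lost) forms the central C=C bond of the linker E-selectively and gives 12. If the free tropolones poison the ruthenium catalyst, they are masked in situ as acetates.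

Step 1 may fail through low turnover of TropC on preparative scale, shunt products, or chelation of iron by the product. The fallback is a de novo chemical ring expansion of the halocarbene type. It cannot branch from a numbered compound, because none of them offers a chemical handle for ring expansion; it sets out from purchased 2-methylanisole (COc1ccccc1C) and comes back to the route at compound 4, so that steps 1 and 2 are not needed. Birch reduction (Li, NH3, t-BuOH) gives 1-methoxy-2-methylcyclohexa-1,4-diene F3. Dibromocarbene (CHBr3, KOtBu, pentane, −10 °C) adds to the enol-ether double bond and gives racemic cis-fused 7,7-dibromo-1-methoxy-6-methylbicyclo[4.1.0]hept-3-ene F4. OsO4/NMO gives racemic 7,7-dibromo-1-methoxy-6-methylbicyclo[4.1.0]heptane-3,4-diol (cis-diol anti to the CBr2 bridge) F5. Oxidation with TFAA/DMSO and then Et3N gives the α-diketone, which enolises, opens the cyclopropane and loses HBr to give 5-bromo-2-hydroxy-4-methoxy-6-methylcyclohepta-2,4,6-trien-1-one F6. HBr/AcOH cleaves the vinylogous methyl ester to 5-bromo-2,4-dihydroxy-6-methylcyclohepta-2,4,6-trien-1-one F7. Stille coupling with (tributylstannyl)methanol (Pd(PPh3)4, dioxane, 90 °C) then gives 4.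

Step 3 may fail through incomplete E/Z equilibration, polymerisation under iodine, or loss of the volatile tetraene. The fallback sets out from compound 5 and comes back to the route at compound 9. It builds every stereodefined double bond with a stabilised ylide and adds the terminal CH2 last. Compound 5 and (triphenylphosphoranylidene)acetaldehyde (1 equiv, toluene, 80 °C) give (2E,4E,6E)-octa-2,4,6-trienal F8. Methylenation of F8 with Ph3P=CH2 (from methyltriphenylphosphonium bromide and KOtBu, THF, 0 °C) gives 9 with no new stereogenic double bond.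

Further compounds
F1 | step 4 | (2R)-2-[(1E)-buta-1,3-dien-1-yl]-8-hydroxy-5-methyl-3,4-dihydrocyclohepta[b]pyran-7(2H)-one | C=C/C=C/[C@H]1CCc2c(C)cc(=O)c(O)cc2O1
F2 | step 4 | (2R,3R)-8-hydroxy-3,5-dimethyl-2-[(1E)-prop-1-en-1-yl]-3,4-dihydrocyclohepta[b]pyran-7(2H)-one | Cc1cc(=O)c(O)cc2c1C[C@@H](C)[C@H](/C=C/C)O2
F3 | step 1 | 1-methoxy-2-methylcyclohexa-1,4-diene | COC1=C(C)CC=CC1
F4 | step 1 | 7,7-dibromo-1-methoxy-6-methylbicyclo[4.1.0]hept-3-ene (racemic, cis-fused, one enantiomer drawn) | CO[C@]12CC=CC[C@@]1(C)C2(Br)Br
F5 | step 1 | 7,7-dibromo-1-methoxy-6-methylbicyclo[4.1.0]heptane-3,4-diol (racemic, cis-diol anti to the CBr2 bridge, one enantiomer drawn) | CO[C@]12C[C@H](O)[C@H](O)C[C@@]1(C)C2(Br)Br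
F6 | step 1 | 5-bromo-2-hydroxy-4-methoxy-6-methylcyclohepta-2,4,6-trien-1-one | COc1cc(O)c(=O)cc(C)c1Br
F7 | step 1 | 5-bromo-2,4-dihydroxy-6-methylcyclohepta-2,4,6-trien-1-one | Oc1cc(O)c(=O)cc(C)c1Br
F8 | step 3 | (2E,4E,6E)-octa-2,4,6-trienal | C/C=C/C=C/C=C/C=O
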